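**Plan**

- Retrosynthesis: the four benzyl ethers come off last. The furan C2=C3 bond is traced back to a 2-boryl-2,3-dihydrobenzofuran, and in that compound C2–C1'' (to ring B) and C3–C1' (to ring C) are cut in one operation, giving benzofuran 8, boronic ester 11 and aryl iodide 10.
- Enabling feature: C2 and C3 of the benzofuran are the two carbons of the enol ether unit O1–C2=C3. C2 carries the 4-hydroxyphenyl ring B and C3 carries the crowded ring C, so both aryl groups can be delivered across an unsubstituted C2=C3 bond, with boron on C2 deciding which ring goes where.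
- Benzofuran 8 is opened at C3–C3a to an aryloxyacetaldehyde acetal. Ring A and ring C both derive from acetophenone 1 through the common phenol 5.
- Forward order: ring A is dressed (steps 1–2), the furan ring is closed onto it (steps 3–4), the ring C iodide is made from the same phenol (steps 5–6), rings B and C are attached together (step 7), the furan is re-aromatised (step 8) and the phenols are freed (step 9).
- Stereochemistry: the target has no stereocentre. The two centres made in step 7 (trans, from anti migration and retentive reductive elimination) are erased in step 8.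

Key step: step 7

Assumption: the target SMILES carries no stereodescriptor, so the C3–C1' aryl–hetaryl axis is treated as configurationally unfixed and no atropisomer control is planned.

**Route**

Step 1
Reactants: 1 2',6'-dihydroxy-4'-methoxyacetophenone; 2 benzyl bromide
Product: 3 1-[2-(benzyloxy)-6-hydroxy-4-methoxyphenyl]ethan-1-one
Conditions: BnBr (1.05 equiv), K2CO3, acetone, reflux
Reagents that add atoms: none
Why: Williamson etherification; after the first benzylation the remaining phenol is locked in a hydrogen bond to the acetyl oxygen and is much less nucleophilic, so the reaction should stop at the monoether.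

Step 2
Reactants: 3 1-[2-(benzyloxy)-6-hydroxy-4-methoxyphenyl]ethan-1-one
Product: 5 3-(benzyloxy)-2-ethyl-5-methoxyphenol, via aryl ethyl carbonate 4 (not isolated)
Conditions: ClCO2Et, Et3N, THF, 0 °C; then NaBH4, H2O, 0 °C to rt
Reagents that add atoms: none
Why: Reductive deoxygenation of an ortho-hydroxyaryl ketone through its carbonate; NaBH4 reduces the ketone, loss of the carbonate gives an ortho-quinone methide, and a second hydride adds to its exocyclic carbon to leave the ethyl group and the free phenol, while the benzyl and methyl ethers are inert.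

Step 3
Reactants: 5 3-(benzyloxy)-2-ethyl-5-methoxyphenol; 6 bromoacetaldehyde diethyl acetal
Product: 7 1-(benzyloxy)-3-(2,2-diethoxyethoxy)-2-ethyl-5-methoxybenzene
Conditions: K2CO3, KI (cat.), DMF, 110 °C
Reagents that add atoms: none
Why: Williamson O-alkylation of the phenoxide with a primary bromide, a standard entry to aryloxyacetaldehyde acetals.

Step 4
Reactants: 7 1-(benzyloxy)-3-(2,2-diethoxyethoxy)-2-ethyl-5-methoxybenzene
Product: 8 6-(benzyloxy)-7-ethyl-4-methoxy-1-benzofuran
Conditions: Amberlyst-15, PhMe, reflux (ethanol distilled off)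
Reagents that add atoms: none
Why: Acid-mediated cyclodehydration of an aryloxyacetaldehyde acetal (intramolecular Friedel–Crafts alkylation by the oxocarbenium ion, then loss of ethanol); the only free position ortho to the ether oxygen is activated by an ortho methoxy and a para benzyloxy group, so a single regioisomer should form.

Step 5
Reactants: 5 3-(benzyloxy)-2-ethyl-5-methoxyphenol; 2 benzyl bromide
Product: 9 1,3-bis(benzyloxy)-2-ethyl-5-methoxybenzene
Conditions: BnBr, K2CO3, DMF, 60 °C
Reagents that add atoms: none
Why: Williamson etherification of the remaining phenol, now free of any hydrogen bond to a carbonyl group.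

Step 6
Reactants: 9 1,3-bis(benzyloxy)-2-ethyl-5-methoxybenzene
Product: 10 1,3-bis(benzyloxy)-2-ethyl-4-iodo-5-methoxybenzene
Conditions: NIS (1.0 equiv), TFA (cat.), MeCN, 0 °C to rt
Reagents that add atoms: N-iodosuccinimide, O=C1CCC(=O)N1I
Why: Electrophilic aromatic iodination; the two free positions of the symmetric ether are equivalent, each ortho to a methoxy and a benzyloxy group and para to the other benzyloxy group, and one equivalent of NIS should stop at the monoiodide.

Step 7
Reactants: 8 6-(benzyloxy)-7-ethyl-4-methoxy-1-benzofuran; 11 2-[4-(benzyloxy)phenyl]-4,4,5,5-tetramethyl-1,3,2-dioxaborolane; 10 1,3-bis(benzyloxy)-2-ethyl-4-iodo-5-methoxybenzene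
Product: 14 racemic trans-2,3-diaryl-2,3-dihydrobenzofuran-2-boronic acid pinacol ester (ring B on C2 anti to ring C on C3; boron syn to ring C; one enantiomer drawn), via 2-lithiobenzofuran 12 (not isolated), via lithium boron ate complex 13 (not isolated)
Conditions: n-BuLi (0.98 equiv), THF, −78 °C; 11, −78 °C to rt; then 10, Pd(OAc)2 (5 mol %), 1,1'-bis(diphenylphosphino)ferrocene (6 mol %), KOTf, THF, 60 °C
Reagents that add atoms: none
Why: Proposed new method: n-BuLi removes the C2 proton of 8 (the most acidic C–H; at −78 °C neither C5 nor a benzylic position should compete, and no lithium halide is formed), 12 adds to the boron of 11 to give ate complex 13, and the cationic divalent arylpalladium generated from 10, zerovalent palladium and KOTf binds the electron-rich enol ether bond C2=C3 at C3, which triggers the 1,2-shift of ring B from boron to C2 (C2–C1'') and is followed by C3–C1' reductive elimination from a benzylic palladium species that has no β-hydrogen. The closest known reaction types are the palladium-catalysed conjunctive cross-coupling of alkenylboron ate complexes with aryl electrophiles and the dearomative three-component reactions in which indol-2-yl or furan-2-yl boron ate complexes are intercepted by carbon electrophiles; new here are the benzofuran-2-yl ate complex, an aryl migrating group paired with an arylpalladium trigger, and a di-ortho-substituted electrophile. No ring is closed, the furan ring is only dearomatised to a 2,3-dihydrobenzofuran. C2 is set by migration of ring B to the face opposite palladium and C3 by reductive elimination with retention, so rings B and C should be trans and boron cis to ring C; the ligand is achiral, the product is racemic, and both centres disappear in step 8. Regioselectivity (ring B to C2, ring C to C3) is fixed by boron sitting on C2, and the chemoselectivity needed, metallate shift over direct Suzuki–Miyaura transfer of an aryl group from boron to palladium, is addressed by the wide bite angle bisphosphine, the halide-free ate complex and KOTf as iodide scavenger. Crowding at C3 between the C4 methoxy group and the 2,6-dioxygenated arylpalladium is the main uncertainty.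

Step 8
Reactants: 14 racemic trans-2,3-diaryl-2,3-dihydrobenzofuran-2-boronic acid pinacol ester
Product: 16 6-(benzyloxy)-3-[2,4-bis(benzyloxy)-3-ethyl-6-methoxyphenyl]-2-[4-(benzyloxy)phenyl]-7-ethyl-4-methoxy-1-benzofuran, via C2 hemiketal 15 (not isolated)
Conditions: NaBO3·4H2O, THF/H2O, rt; then crude 15, TsOH·H2O (cat.), PhMe, 60 °C
Reagents that add atoms: none
Why: Perborate oxidation of the C–B bond (1,2-shift of carbon from boron to oxygen with retention) gives the hemiketal, which may equilibrate with its ring-opened hydroxy ketone, and acid-catalysed dehydration through the oxocarbenium ion stabilised by O1 and ring B, with loss of the C3 proton, restores the aromatic furan and removes both stereocentres.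

Step 9
Reactants: 16 6-(benzyloxy)-3-[2,4-bis(benzyloxy)-3-ethyl-6-methoxyphenyl]-2-[4-(benzyloxy)phenyl]-7-ethyl-4-methoxy-1-benzofuran
Product: 17 Effphenol A
Conditions: H2 (1 atm), Pd/C, EtOAc/MeOH, rt
Reagents that add atoms: none
Why: Hydrogenolysis of four aryl benzyl ethers over palladium; the tetrasubstituted aromatic furan bond and the methyl ethers should not react at one atmosphere and room temperature.

**Compound list**

1 | 2',6'-dihydroxy-4'-methoxyacetophenone | CC(=O)c1c(O)cc(OC)cc1O | starting material
2 | benzyl bromide | BrCc1ccccc1 | starting material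
3 | 1-[2-(benzyloxy)-6-hydroxy-4-methoxyphenyl]ethan-1-one | CC(=O)c1c(O)cc(OC)cc1OCc1ccccc1 | intermediate
4 | 2-acetyl-3-(benzyloxy)-5-methoxyphenyl ethyl carbonate | CCOC(=O)Oc1cc(OC)cc(OCc2ccccc2)c1C(C)=O | intermediate (not isolated)
5 | 3-(benzyloxy)-2-ethyl-5-methoxyphenol | CCc1c(O)cc(OC)cc1OCc1ccccc1 | intermediate
6 | bromoacetaldehyde diethyl acetal | CCOC(CBr)OCC | starting material
7 | 1-(benzyloxy)-3-(2,2-diethoxyethoxy)-2-ethyl-5-methoxybenzene | CCOC(COc1cc(OC)cc(OCc2ccccc2)c1CC)OCC | intermediate
8 | 6-(benzyloxy)-7-ethyl-4-methoxy-1-benzofuran | CCc1c(OCc2ccccc2)cc(OC)c2ccoc12 | intermediate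
9 | 1,3-bis(benzyloxy)-2-ethyl-5-methoxybenzene | CCc1c(OCc2ccccc2)cc(OC)cc1OCc1ccccc1 | intermediate
10 | 1,3-bis(benzyloxy)-2-ethyl-4-iodo-5-methoxybenzene | CCc1c(OCc2ccccc2)cc(OC)c(I)c1OCc1ccccc1 | intermediate
11 | 2-[4-(benzyloxy)phenyl]-4,4,5,5-tetramethyl-1,3,2-dioxaborolane | CC1(C)OB(OC1(C)C)c1ccc(OCc2ccccc2)cc1 | starting material
12 | [6-(benzyloxy)-7-ethyl-4-methoxy-1-benzofuran-2-yl]lithium | CCc1c(OCc2ccccc2)cc(OC)c2cc([Li])oc12 | intermediate (not isolated)
13 | lithium [6-(benzyloxy)-7-ethyl-4-methoxy-1-benzofuran-2-yl][4-(benzyloxy)phenyl](pinacolato)borate | [Li+].CCc1c(OCc2ccccc2)cc(OC)c2cc(oc12)[B-]1(OC(C)(C)C(C)(C)O1)c1ccc(OCc2ccccc2)cc1 | intermediate (not isolated)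
14 | racemic 2-{6-(benzyloxy)-3-[2,4-bis(benzyloxy)-3-ethyl-6-methoxyphenyl]-2-[4-(benzyloxy)phenyl]-7-ethyl-4-methoxy-2,3-dihydro-1-benzofuran-2-yl}-4,4,5,5-tetramethyl-1,3,2-dioxaborolane, aryl groups on C2 and C3 trans, boron cis to ring C (one enantiomer drawn) | CCc1c(OCc2ccccc2)cc(OC)c2[C@@H](c3c(OC)cc(OCc4ccccc4)c(CC)c3OCc3ccccc3)[C@@](c3ccc(OCc4ccccc4)cc3)(B3OC(C)(C)C(C)(C)O3)Oc12 | intermediate
15 | racemic 6-(benzyloxy)-3-[2,4-bis(benzyloxy)-3-ethyl-6-methoxyphenyl]-2-[4-(benzyloxy)phenyl]-7-ethyl-4-methoxy-2,3-dihydro-1-benzofuran-2-ol, OH cis to ring C (one enantiomer drawn) | CCc1c(OCc2ccccc2)cc(OC)c2[C@@H](c3c(OC)cc(OCc4ccccc4)c(CC)c3OCc3ccccc3)[C@@](c3ccc(OCc4ccccc4)cc3)(O)Oc12 | intermediate (not isolated)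
16 | 6-(benzyloxy)-3-[2,4-bis(benzyloxy)-3-ethyl-6-methoxyphenyl]-2-[4-(benzyloxy)phenyl]-7-ethyl-4-methoxy-1-benzofuran | CCc1c(OCc2ccccc2)cc(OC)c2c(-c3c(OC)cc(OCc4ccccc4)c(CC)c3OCc3ccccc3)c(-c3ccc(OCc4ccccc4)cc3)oc12 | intermediate
17 | Effphenol A, 2-ethyl-4-[7-ethyl-6-hydroxy-2-(4-hydroxyphenyl)-4-methoxy-1-benzofuran-3-yl]-5-methoxybenzene-1,3-diol | CCc1c(O)cc(OC)c(-c2c(-c3ccc(O)cc3)oc3c(CC)c(O)cc(OC)c23)c1O | target

**Summary**

Total step count: 9. Longest linear sequence: 7 steps (1, 2, 3, 4, 7, 8, 9; the branch through steps 5 and 6 is equally long).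

Steps most likely to fail:

1. Step 7. The arylpalladium intermediate may take an aryl group from boron by direct transmetalation, or fail to engage the crowded C3 position, so that biaryls or recovered benzofuran result instead of the conjunctive product. The fallback installs the two aryl groups one after the other by known couplings, setting out from 8 and returning at 16.
   - Lithiation of 8 (through 12) and an iodine quench should give 6-(benzyloxy)-7-ethyl-2-iodo-4-methoxy-1-benzofuran F1.
   - Suzuki–Miyaura coupling of F1 with boronic ester 11 (Pd(PPh3)4, K2CO3, dioxane/H2O) should give 6-(benzyloxy)-2-[4-(benzyloxy)phenyl]-7-ethyl-4-methoxy-1-benzofuran F2.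
   - NBS bromination at C3, the nucleophilic β-carbon of the 2-aryl enol ether, should give 6-(benzyloxy)-2-[4-(benzyloxy)phenyl]-3-bromo-7-ethyl-4-methoxy-1-benzofuran F3.
   - In parallel, Miyaura borylation of iodide 10 (bis(pinacolato)diboron, PdCl2(dppf), KOAc, dioxane) should give 2-[2,4-bis(benzyloxy)-3-ethyl-6-methoxyphenyl]-4,4,5,5-tetramethyl-1,3,2-dioxaborolane F4.
   - A hindered Suzuki–Miyaura coupling of F3 with F4 (Pd(OAc)2, SPhos, K3PO4, PhMe/H2O, 100 °C) forms C3–C1' and rejoins the route at 16, bypassing 14 and step 8.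

2. Step 4. Under the acidic cyclisation conditions the benzyl ether may be cleaved or migrate onto the electron-rich ring, and the arene may oligomerise. The fallback builds the furan ring without a Friedel–Crafts step, setting out from 5 and returning at 8.
   - Allylation (allyl bromide, K2CO3, acetone) should give 1-(allyloxy)-3-(benzyloxy)-2-ethyl-5-methoxybenzene F5.
   - Aromatic Claisen rearrangement (PhNEt2, 190 °C) to the only free ortho position should give 6-allyl-3-(benzyloxy)-2-ethyl-5-methoxyphenol F6.
   - Lemieux–Johnson cleavage (OsO4 cat., NaIO4, 2,6-lutidine, dioxane/H2O) should give an aldehyde that closes to 6-(benzyloxy)-7-ethyl-4-methoxy-2,3-dihydro-1-benzofuran-2-ol F7.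
   - Mild dehydration (TsOH cat., PhMe, 60 °C) should then give 8.

3. Step 8. Oxidation of the hindered tertiary α-oxygenated C–B bond may be slow, and ring opening or protodeboronation may compete in the basic peroxide medium. The fallback changes the oxidation level at which the furan is restored, setting out from 14 and returning at 16.
   - Protodeboronation of the tertiary benzylic boronic ester with TBAF·3H2O in toluene should give racemic trans-6-(benzyloxy)-3-[2,4-bis(benzyloxy)-3-ethyl-6-methoxyphenyl]-2-[4-(benzyloxy)phenyl]-7-ethyl-4-methoxy-2,3-dihydro-1-benzofuran F8.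
   - Dehydrogenation with DDQ (dioxane, 80 °C) should give 16.

Further compounds
F1 | step 7 | 6-(benzyloxy)-7-ethyl-2-iodo-4-methoxy-1-benzofuran | CCc1c(OCc2ccccc2)cc(OC)c2cc(I)oc12
F2 | step 7 | 6-(benzyloxy)-2-[4-(benzyloxy)phenyl]-7-ethyl-4-methoxy-1-benzofuran | CCc1c(OCc2ccccc2)cc(OC)c2cc(-c3ccc(OCc4ccccc4)cc3)oc12
F3 | step 7 | 6-(benzyloxy)-2-[4-(benzyloxy)phenyl]-3-bromo-7-ethyl-4-methoxy-1-benzofuran | CCc1c(OCc2ccccc2)cc(OC)c2c(Br)c(-c3ccc(OCc4ccccc4)cc3)oc12
F4 | step 7 | 2-[2,4-bis(benzyloxy)-3-ethyl-6-methoxyphenyl]-4,4,5,5-tetramethyl-1,3,2-dioxaborolane | CCc1c(OCc2ccccc2)cc(OC)c(B2OC(C)(C)C(C)(C)O2)c1OCc1ccccc1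
F5 | step 4 | 1-(allyloxy)-3-(benzyloxy)-2-ethyl-5-methoxybenzene | C=CCOc1cc(OC)cc(OCc2ccccc2)c1CC
F6 | step 4 | 6-allyl-3-(benzyloxy)-2-ethyl-5-methoxyphenol | C=CCc1c(O)c(CC)c(OCc2ccccc2)cc1OC
F7 | step 4 | racemic 6-(benzyloxy)-7-ethyl-4-methoxy-2,3-dihydro-1-benzofuran-2-ol | CCc1c(OCc2ccccc2)cc(OC)c2CC(O)Oc12
F8 | step 8 | racemic trans-6-(benzyloxy)-3-[2,4-bis(benzyloxy)-3-ethyl-6-methoxyphenyl]-2-[4-(benzyloxy)phenyl]-7-ethyl-4-methoxy-2,3-dihydro-1-benzofuran (one enantiomer drawn) | CCc1c(OCc2ccccc2)cc(OC)c2[C@@H](c3c(OC)cc(OCc4ccccc4)c(CC)c3OCc3ccccc3)[C@H](c3ccc(OCc4ccccc4)cc3)Oc12
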